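The runs come from a simulation for substances that don't exist, and the scatter is random.

This flask is slow: larch has made 0.8% of left-handed product by 6.00 h, and its curve starts flat, with 0.1% at 2.00 h.

common to all: left-handed substrate 0.10 M; right-handed substrate 0.10 M; racemization catalyst 10 mM

|  | solid reagent | free catalyst | remark | time |
|---|---|---|---|---|
| larch | 0.22 M | 0.50 mM | the very flask that is asked about, followed so far |  |
| birch | 0.22 M | 0.34 mM | run made earlier |  |
| flask | 0.220 M | 0.50 mM |  | 50 h |

| run | time / h | left-handed substrate / % | right-handed substrate / % | left-handed product / % |
|---|---|---|---|---|
| larch | 0.833 | 49.6 | 50.1 | 0 |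
| larch | 2.00 | 49.1 | 49.2 | 0.1 |
| larch | 4.00 | 49.6 | 50.4 | 0.4 |
| larch | 6.00 | 49.1 | 50.4 | 0.8 |
| birch | 6.00 | 50.6 | 51.1 | 1.4 |
| birch | 20.0 | 47.4 | 48.9 | 3.0 |
| birch | 30.0 | 48.1 | 47.5 | 4.2 |
| birch | 48.0 | 46.6 | 48.3 | 4.1 |

(standard deviation of a reading: 0.5 percentage points)

- free catalyst is single-handed; left-handed substrate and right-handed substrate are mirror images of each other, charged as a racemate, each of them at the stated concentration
- given per volume of solution although it is solid: solid reagent
- the numbers in the tables scatter with a standard deviation of 0.5 percentage points
- at the start none of the solid reagent is in solution
- an excess is below zero if the other one leads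

* part of the left-handed substrate and right-handed substrate charged together that has reacted at 50 h
* excess of left-handed product over right-handed product in the product at 50 h
* excess of right-handed substrate over left-handed substrate among what is left of the two at 50 h

Birch draws the rest of the curve. It climbs through 3.0% at 20.0 h to 4.2% at 30.0 h, and that is the knee, for it reads 4.1% at 48.0 h. I read the level as 4.15%. Birch still holds 46.6% of left-handed and 48.3% of right-handed substrate, so I charge the stall to the catalyst. That level is 24.4 left-handed product per free catalyst charged: the turnover allowance, in the usual term the turnover number.

Scaled to 0.50 mM of free catalyst, the allowance puts the level of the asked flask, larch carried on, at 6.10% of left-handed product. The asked 50 h lies later than the knee of birch, so I commit to that level, with c a little above it. Right-handed product is never read, so I put no figure on eP. A racemate has zero as the mark for eS, and the right-minus-left gap in birch averages 0.55 percentage points over its last two readings, so I put eS near zero.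

The forecast gives c 6.5%, eP 90% and eS 0.8%, reading the stall as “catalyst death after limited turnovers”. The flask gives c 6.80%, eP 93.9% and eS 0.0544%.

    solid reagent ⇌ partner, rate k1*(cs1 - [partner]) while solid is left; crystals form when [partner] > cs1 (solubility = 0.0980 M, k = 0.0410 /h)
    partner + free catalyst + left-handed substrate → free catalyst + left-handed product (k = 1100 /M²/h)
    partner + free catalyst + right-handed substrate → free catalyst + right-handed product (k = 34.0 /M²/h)
    left-handed substrate + racemization catalyst ⇌ right-handed substrate + racemization catalyst, rate k4*[racemization catalyst]*[left-handed substrate] forward; the back reaction follows from the equilibrium constant (k = 18.0 /M/h)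
    free catalyst → spent catalyst (k = 0.100 /h)

In the asked flask at 50.0 h, 6.60% of left-handed product stands against my 6.10%, and free catalyst is down to 0.674% of its charge. Both products together make 27.2 turnovers. The neighbour flask, with 1.3 × 10⁻⁴ M of free catalyst, gets the same reckoning: 24.4 turnovers give 1.59%. It reaches 1.91% of left-handed product, with c 1.97% at eP 94.0%, which is 30.3 turnovers for both products together, and its free catalyst stands at 0.674% of the charge at 50.0 h.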